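## Retrosynthetic overview
1. The C1–O(aryl) bond is made last, by Mitsunobu coupling of the free C15 tetraol with the 7-OH of 5,7-dihydroxycoumarin. No ring of the target is built, because the coumarin bicycle is bought intact.
2. The key disconnection is C8–C9. C9 is used as an oxiranyl anion, an alpha-oxygenated carbanion in which an epoxide carbon acts as donor instead of acceptor. C8, the acceptor carbon of an allylic alcohol, is likewise turned into a donor as an (E)-allylboronate.
3. The two carbons are joined on boron by a stereospecific 1,2-metallate shift. Oxidation of C–B to C–OH then gives the syn-9,10-diol from the single C10 stereocentre.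
4. The C10 fragment comes from geraniol by silyl protection, (E)-selective SeO2 hydroxylation and Pd-catalysed borylation.
5. The C5 fragment comes from methyl (S)-glycidate and 2 MeLi, with a silyl trap in the same flask. Its oxirane is the only other ring in the route and is opened in the key step.

Assumption: farnesane numbering is used for the side chain (C1 = OCH2, C11 = carbinol carbon bearing two methyl groups), and geraniol, methyl (S)-glycidate and 5,7-dihydroxycoumarin are taken as catalogue chemicals.

## Route

Step 1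
Reactants: 1 geraniol
Product: 2 tert-butyl{[(2E)-3,7-dimethylocta-2,6-dien-1-yl]oxy}diphenylsilane (geranyl TBDPS ether)
Conditions: TBDPSCl (1.05 equiv), imidazole (2 equiv), CH2Cl2, 0 °C → rt
Reagents that add atoms: tert-butyl(chloro)diphenylsilane, CC(C)(C)[Si](Cl)(c1ccccc1)c1ccccc1
Why: Imidazole-promoted silyl ether protection of the only hydroxyl group gives an ether that withstands SeO2, the cationic palladium catalyst and the lithium amide, and it creates no stereocentre.

Step 2
Reactants: 2 geranyl TBDPS ether
Product: 3 (2E,6E)-8-[(tert-butyldiphenylsilyl)oxy]-2,6-dimethylocta-2,6-dien-1-ol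
Conditions: SeO2 (0.15 equiv), t-BuOOH (3 equiv), salicylic acid (0.1 equiv), CH2Cl2, 0 °C → rt; the minor enal is removed by chromatography
Reagents that add atoms: tert-butyl hydroperoxide, CC(C)(C)OO (terminal source of the new oxygen atom); SeO2, O=[Se]=O (catalyst that hands the oxygen on)
Why: Riley allylic oxidation (ene reaction, then [2,3]-sigmatropic shift) attacks the more electron-rich distal trisubstituted alkene and hydroxylates only the methyl group trans to the chain, which fixes the (6E) geometry.

Step 3
Reactants: 3 allylic alcohol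
Product: 4 tert-butyl{[(2E,6E)-3,7-dimethyl-8-(4,4,5,5-tetramethyl-1,3,2-dioxaborolan-2-yl)octa-2,6-dien-1-yl]oxy}diphenylsilane
Conditions: B2pin2 (1.5 equiv), [Pd(MeCN)4](BF4)2 (5 mol %), DMSO/MeOH 1:1, rt → 40 °C
Reagents that add atoms: bis(pinacolato)diboron, CC1(C)OB(OC1(C)C)B1OC(C)(C)C(C)(C)O1
Why: In this palladium-catalysed allylic borylation of a free allylic alcohol, B2pin2 reduces the divalent palladium salt to zerovalent palladium, a boron Lewis acid from the BF4 counter-ion activates the hydroxyl, and the syn eta-3-allyl complex is borylated at its unhindered CH2 terminus to give the linear (E)-allylboronate, while the C1 silyl ether is too poor a leaving group to ionise.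

Step 4
Reactants: 5 methyl (S)-glycidate
Product: 7 triethyl({2-[(2S)-oxiran-2-yl]propan-2-yl}oxy)silane, via lithium alkoxide 6 (not isolated)
Conditions: MeLi (2.05 equiv, halide-free), Et2O, −78 °C, 1 h; then TESCl (2.2 equiv), THF, −78 °C → rt
Reagents that add atoms: methyllithium, [Li]C (two CH3 groups); chlorotriethylsilane, CC[Si](Cl)(CC)CC
Why: Double 1,2-addition of MeLi to the ester is faster at −78 °C than epoxide opening or alpha-deprotonation, and the resulting tertiary lithium alkoxide is silylated in the same flask, so the C10 stereocentre is taken unchanged from the chiral-pool glycidate.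

Step 5 (key step)
Reactants: 4 allylboronate; 7 (S)-epoxide
Product: 11 (2E,6E,9R,10S)-1-[(tert-butyldiphenylsilyl)oxy]-3,7,11-trimethyl-10,11-bis[(triethylsilyl)oxy]dodeca-2,6-dien-9-ol, via oxiranyllithium 8 (not isolated), via lithium boronate complex 9 (not isolated), via beta-silyloxy boronic ester 10 (not isolated)
Conditions: 7 (1.5 equiv) + 4 (1.0 equiv), lithium 2,2,6,6-tetramethylpiperidide (1.6 equiv, from the amine + n-BuLi), THF, −30 °C, 2 h; TESOTf (1.6 equiv), −78 °C → rt; then aq. NaOH, 30% H2O2, THF, 0 °C
Reagents that add atoms: triethylsilyl trifluoromethanesulfonate, CC[Si](CC)(CC)OS(=O)(=O)C(F)(F)F; hydrogen peroxide, OO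
Why: This is a lithiation–borylation with an oxiranyl anion (Matteson-type 1,2-metallate rearrangement) in which the hindered amide removes the epoxide CH2 proton trans to the bulky side chain (C11 has no hydrogen, so no allylic-alcohol isomerisation, and the C10 oxygen is the ring oxygen, so no beta-elimination) to give an alpha-oxygenated carbanion, so that C9 reacts with reversed polarity as a donor although it is an acceptor in 7, just as C8 was the acceptor carbon of 3; boron captures it with retention, TESOTf pulls on the epoxide oxygen, the allyl CH2 migrates from boron to C9 anti to the breaking C9–O bond (inversion, no allyl transposition, (E)-alkene kept), and the retentive C–B oxidation delivers only the syn (9R,10S) array from the single C10 stereocentre.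

Step 6
Reactants: 11 tris-silyl ether
Product: 12 (2E,6E,9R,10S)-3,7,11-trimethyldodeca-2,6-diene-1,9,10,11-tetrol
Conditions: TBAF (5 equiv), THF, rt → 40 °C
Reagents that add atoms: none
Why: Fluoride-driven desilylation (strong Si–F bond) frees all four hydroxyl groups without touching the alkenes or the two carbinol stereocentres.

Step 7
Reactants: 12 tetraol; 13 5,7-dihydroxycoumarin
Product: 14 5-hydroxy-7-{[(2E,6E,9R,10S)-9,10,11-trihydroxy-3,7,11-trimethyldodeca-2,6-dien-1-yl]oxy}-2H-chromen-2-one (target)
Conditions: 13 (2 equiv), PPh3 (1.15 equiv), DIAD (1.1 equiv, slow addition), THF, 0 °C → rt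
Reagents that add atoms: none
Why: In this Mitsunobu etherification only the unhindered primary allylic alcohol of 12 gives a reactive alkoxyphosphonium salt at 0 °C, and the more acidic, sterically free 7-OH of 13 (the 5-OH is peri to H-4) is the phenoxide that displaces it by SN2, so no stereocentre or alkene is touched.

## Compound list
1 | geraniol | C/C(=C\CO)CCC=C(C)C | starting material
2 | geranyl TBDPS ether | C/C(=C\CO[Si](c1ccccc1)(c1ccccc1)C(C)(C)C)CCC=C(C)C | intermediate
3 | (2E,6E)-8-[(tert-butyldiphenylsilyl)oxy]-2,6-dimethylocta-2,6-dien-1-ol | C/C(=C\CO[Si](c1ccccc1)(c1ccccc1)C(C)(C)C)CC/C=C(\C)CO | intermediate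
4 | (2E,6E)-8-Bpin geranyl TBDPS ether | C/C(=C\CO[Si](c1ccccc1)(c1ccccc1)C(C)(C)C)CC/C=C(\C)CB1OC(C)(C)C(C)(C)O1 | intermediate
5 | methyl (S)-glycidate | COC(=O)[C@@H]1CO1 | starting material
6 | lithium 2-[(2S)-oxiran-2-yl]propan-2-olate | [Li+].[O-]C(C)(C)[C@@H]1CO1 | intermediate (not isolated)
7 | triethyl({2-[(2S)-oxiran-2-yl]propan-2-yl}oxy)silane | CC[Si](CC)(CC)OC(C)(C)[C@@H]1CO1 | intermediate
8 | [(2R,3S)-3-{2-[(triethylsilyl)oxy]propan-2-yl}oxiran-2-yl]lithium (Li trans to the side chain) | CC[Si](CC)(CC)OC(C)(C)[C@H]1O[C@@H]1[Li] | intermediate (not isolated)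
9 | lithium boronate complex of 4 and 8 (boron on C9 with retention, trans to the side chain) | [Li+].C/C(=C\CO[Si](c1ccccc1)(c1ccccc1)C(C)(C)C)CC/C=C(\C)C[B-]1(OC(C)(C)C(C)(C)O1)[C@H]2O[C@@H]2C(C)(C)O[Si](CC)(CC)CC | intermediate (not isolated)
10 | (2E,6E,9R,10S)-9-Bpin-1-(TBDPS-oxy)-10,11-bis(TES-oxy)-3,7,11-trimethyldodeca-2,6-diene | C/C(=C\CO[Si](c1ccccc1)(c1ccccc1)C(C)(C)C)CC/C=C(\C)C[C@@H](B1OC(C)(C)C(C)(C)O1)[C@H](O[Si](CC)(CC)CC)C(C)(C)O[Si](CC)(CC)CC | intermediate (not isolated)
11 | (2E,6E,9R,10S)-1-(TBDPS-oxy)-10,11-bis(TES-oxy)-3,7,11-trimethyldodeca-2,6-dien-9-ol | C/C(=C\CO[Si](c1ccccc1)(c1ccccc1)C(C)(C)C)CC/C=C(\C)C[C@@H](O)[C@H](O[Si](CC)(CC)CC)C(C)(C)O[Si](CC)(CC)CC | intermediate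
12 | (2E,6E,9R,10S)-3,7,11-trimethyldodeca-2,6-diene-1,9,10,11-tetrol | C/C(=C\CO)CC/C=C(\C)C[C@@H](O)[C@H](O)C(C)(C)O | intermediate
13 | 5,7-dihydroxycoumarin | Oc1cc(O)c2ccc(=O)oc2c1 | starting material
14 | 5-hydroxy-7-{[(2E,6E,9R,10S)-9,10,11-trihydroxy-3,7,11-trimethyldodeca-2,6-dien-1-yl]oxy}-2H-chromen-2-one | C/C(=C\COc1cc(O)c2ccc(=O)oc2c1)CC/C=C(\C)C[C@@H](O)[C@H](O)C(C)(C)O | target

## Step count and risks
Total steps: 7. Longest linear sequence: 6 (steps 1, 2, 3, 5, 6, 7, from geraniol).

**Step 5.** The amide base may deprotonate allylboronate 4 at C8, or the hindered oxiranyllithium may decay before boron captures it. The fallback makes the carbanion by transmetalation instead of by deprotonation in the presence of 4.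
- It sets out from 7. Lithiation with s-BuLi/sparteine (ligand enantiomer matched to 7; Et2O–hexane, −90 °C) and quenching with Bu3SnCl give the storable trans-epoxystannane F1.
- Tin–lithium exchange with n-BuLi (THF, −90 °C, retention) regenerates 8 free of any amine base.
- Boronate 4 is then added, followed by TESOTf and NaOH/H2O2, and the route is rejoined at 11.

**Step 7.** Two selectivities are asked of one reaction: primary alcohol against the triol, and 7-OH against 5-OH. The fallback masks both partners; it sets out from 12 and 13 and comes back at 14.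
- Compound 12 is treated with 2,2-dimethoxypropane/PPTS and then briefly with MeOH, which gives the acetonide alcohol F2.
- Compound 13 is peracetylated (Ac2O, pyridine) to 5,7-diacetoxycoumarin F3.
- The more activated and unhindered 7-acetate of F3 is cleaved with PhSH/imidazole in NMP, which gives 5-acetoxy-7-hydroxycoumarin F4.
- Mitsunobu coupling of F2 with F4 gives the acetate acetonide ether F5.
- K2CO3/MeOH gives the acetonide of the target F6, and 80% aqueous AcOH at rt releases 14.

**Step 3.** The cationic palladium/methanol medium may cause protodeborylation or erode the silyl ether. The fallback replaces direct hydroxyl activation by a halide route; it sets out from 3 and comes back at 4.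
- An Appel reaction (CBr4, PPh3, CH2Cl2, 0 °C) gives the allylic bromide F7.
- F7 undergoes oxidative addition to zerovalent palladium (Pd2(dba)3, 2.5 mol %) and is borylated with B2pin2 in THF at 60 °C under neutral conditions, which gives 4.

## Further compounds
F1 | step 5 | trans-epoxystannane, tributyl[(2R,3R)-3-{2-[(triethylsilyl)oxy]propan-2-yl}oxiran-2-yl]stannane | CCCC[Sn](CCCC)(CCCC)[C@H]1O[C@@H]1C(C)(C)O[Si](CC)(CC)CC
F2 | step 7 | acetonide alcohol, 2-[(4S,5R)-5-[(2E,6E)-8-hydroxy-2,6-dimethylocta-2,6-dien-1-yl]-2,2-dimethyl-1,3-dioxolan-4-yl]propan-2-ol | C/C(=C\CO)CC/C=C(\C)C[C@H]1OC(C)(C)O[C@@H]1C(C)(C)O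
F3 | step 7 | 5,7-diacetoxycoumarin | CC(=O)Oc1cc(OC(C)=O)c2ccc(=O)oc2c1
F4 | step 7 | 5-acetoxy-7-hydroxycoumarin | Oc1cc(OC(C)=O)c2ccc(=O)oc2c1
F5 | step 7 | acetate acetonide ether (5-O-acetyl 9,10-O-isopropylidene derivative of 14) | C/C(=C\COc1cc(OC(C)=O)c2ccc(=O)oc2c1)CC/C=C(\C)C[C@H]1OC(C)(C)O[C@@H]1C(C)(C)O
F6 | step 7 | acetonide of the target (9,10-O-isopropylidene derivative of 14) | C/C(=C\COc1cc(O)c2ccc(=O)oc2c1)CC/C=C(\C)C[C@H]1OC(C)(C)O[C@@H]1C(C)(C)O
F7 | step 3 | allylic bromide, {[(2E,6E)-8-bromo-3,7-dimethylocta-2,6-dien-1-yl]oxy}(tert-butyl)diphenylsilane | C/C(=C\CO[Si](c1ccccc1)(c1ccccc1)C(C)(C)C)CC/C=C(\C)CBr
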